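## Retrosynthetic overview

1. Target 15 ⇐ α-bromo ketone 14 by hydride reduction (C3–OH cis to C2–Br); 14 ⇐ allylsilane enone 13 by desilylative deconjugation (CH2SiMe3 is a masked exocyclic methylene).
2. 13 ⇐ silyl dienol ether 12 by catalyst-controlled bromination at C2; 12 and 11 ⇐ vinylogous ester 9 by Me3SiCH2 addition and enone transposition.
3. 9 ⇐ 8 by carbonyl-anchored bromochlorination of the ring B alkene (sets C8 and C9).
4. 8 ⇐ exocyclic enone 6 + isoprene by an organocatalytic asymmetric Diels–Alder reaction (spiro C6, the first stereocentre); 6 ⇐ dimedone.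
5. Ring order: ring A is bought as dimedone, ring B is formed by the cycloaddition. Spiro compounds are numbered as in the target (C1 CMe2, C2 CHBr, C3 CHOH, C5 C=CH2, C6 spiro, C8 CHBr, C9 CMeCl).

Assumption: the SMILES is read as the (2S,3R,6S,8S,9S) isomer, and for each chiral catalyst the antipode that gives the stated configuration is fixed once on small scale.

## Route

Step 1
Reactants: 1 5,5-dimethylcyclohexane-1,3-dione (dimedone); 2 2-methylpropan-1-ol
Product: 3 5,5-dimethyl-3-(2-methylpropoxy)cyclohex-2-en-1-one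
Conditions: p-TsOH·H2O (2 mol%), toluene, reflux, Dean–Stark trap
Reagents that add atoms: 2-methylpropan-1-ol (compound 2), CC(C)CO
Why: Acid-catalysed vinylogous esterification of the enolised symmetric 1,3-dione, driven by azeotropic removal of water; the isobutyl ether is chosen because it resists dealkylation later, and no stereocentre is formed.

Step 2
Reactants: 3 5,5-dimethyl-3-(2-methylpropoxy)cyclohex-2-en-1-one
Product: 6 5,5-dimethyl-6-methylidene-3-(2-methylpropoxy)cyclohex-2-en-1-one, via Mannich base 4 (not isolated), via trimethylammonium iodide 5 (not isolated)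
Conditions: LiN(i-Pr)2, THF, −78 °C; CH2=NMe2+ I−, −78 to 0 °C; then MeI, CH2Cl2, rt; then aq NaHCO3, rt
Reagents that add atoms: N,N-dimethylmethyleneiminium iodide (Eschenmoser's salt), C=[N+](C)C.[I-]
Why: Kinetic deprotonation of a 3-alkoxy enone occurs only at C6 (Stork–Danheiser enolate), the enolate undergoes a Mannich reaction with the iminium salt, and N-methylation followed by mild-base E1cB loss of trimethylamine gives the exocyclic enone; no stereocentre remains.

Step 3
Reactants: 6 5,5-dimethyl-6-methylidene-3-(2-methylpropoxy)cyclohex-2-en-1-one; 7 isoprene (2-methylbuta-1,3-diene)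
Product: 8 (6R)-1,1,9-trimethyl-3-(2-methylpropoxy)spiro[5.5]undeca-3,8-dien-5-one
Conditions: IDPi Brønsted acid (3 mol%, the enantiomer that delivers (6R)-8; BINOL-derived imidodiphosphorimidate with 3,3′-aryl groups and an N-triflyl core), isoprene (5 equiv), toluene, −40 °C
Reagents that add atoms: isoprene (compound 7), C=CC(C)=C
Why: Organocatalytic asymmetric Diels–Alder reaction of an exocyclic enone, an established use of confined IDPi acids for spirocyclizing cycloadditions: the O-protonated s-cis enone is held in the chiral anion pocket, isoprene adds to one face of the C6=CH2 bond with para regiochemistry (the CH2 next to the methyl-bearing carbon bonds to the exocyclic carbon, which becomes C11), and this sets the spiro centre (R in 8, the same spatial arrangement as 6S in the target).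

Step 4
Reactants: 8 (6R)-1,1,9-trimethyl-3-(2-methylpropoxy)spiro[5.5]undeca-3,8-dien-5-one
Product: 9 (6R,8S,9S)-8-bromo-9-chloro-1,1,9-trimethyl-3-(2-methylpropoxy)spiro[5.5]undec-3-en-5-one
Conditions: TiCl4 (1.1 equiv), 2,6-di-tert-butyl-4-methylpyridine (0.2 equiv), CH2Cl2, −78 °C, 15 min; then N-bromosuccinimide (1.05 equiv), −78 to −50 °C; then H2O
Reagents that add atoms: N-bromosuccinimide, O=C1CCC(=O)N1Br; TiCl4, Cl[Ti](Cl)(Cl)Cl
Why: Proposed new method: a ketone-anchored bromochlorination in which TiCl4 binds the C5 carbonyl, which is axial on ring B with its oxygen lying under the cyclohexene because the CMe2 carbon must be equatorial, so that the enol ether is switched off as a nucleophile, the lower face of C8=C9 is blocked, N-bromosuccinimide can form the bromonium ion only on the face syn to the CMe2 arm, and a titanium-bound chloride is passed across the ring to the tertiary C9 anti to bromine (Markovnikov), which sets (8S,9S) with both halogens equatorial; the closest known reaction type is the titanium-alkoxide-directed bromochlorination of allylic alcohols, where chloride is likewise delivered from titanium, and the anchor is needed because plain anti addition to this locked ring is expected to favour the diaxial isomer with bromine syn to the carbonyl arm.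

Step 5
Reactants: 9 (6R,8S,9S)-8-bromo-9-chloro-1,1,9-trimethyl-3-(2-methylpropoxy)spiro[5.5]undec-3-en-5-one
Product: 11 (6R,8S,9S)-8-bromo-9-chloro-1,1,9-trimethyl-5-[(trimethylsilyl)methyl]spiro[5.5]undec-4-en-3-one, via tertiary carbinol 10 (not isolated)
Conditions: Me3SiCH2Li, CeCl3, THF, −78 °C; then 0.5 M aq HCl, 0 °C, 15 min
Reagents that add atoms: (trimethylsilyl)methyllithium, [Li]C[Si](C)(C)C; water, O
Why: The weakly basic organocerium reagent adds 1,2 to the hindered vinylogous-ester carbonyl without touching the secondary bromide or tertiary chloride, and brief dilute acid then effects the Stork–Danheiser enone transposition (water attacks the alkoxy-allyl cation at C3, isobutanol leaves), a known way to β-(silylmethyl) enones that leaves C6, C8 and C9 untouched.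

Step 6
Reactants: 11 (6R,8S,9S)-8-bromo-9-chloro-1,1,9-trimethyl-5-[(trimethylsilyl)methyl]spiro[5.5]undec-4-en-3-one
Product: 12 tert-butyl{[(6R,8S,9S)-8-bromo-9-chloro-1,1,9-trimethyl-5-[(trimethylsilyl)methyl]spiro[5.5]undeca-2,4-dien-3-yl]oxy}dimethylsilane
Conditions: LiN(i-Pr)2, THF, −78 °C; then t-BuMe2SiOTf, −78 °C; non-aqueous work-up (pentane)
Reagents that add atoms: tert-butyldimethylsilyl trifluoromethanesulfonate, CC(C)(C)[Si](C)(C)OS(=O)(=O)C(F)(F)F
Why: Kinetic enolisation of the enone with a lithium amide takes the α′ hydrogen at C2 (the only CH2 next to the carbonyl) and O-silylation gives the cross-conjugated silyl dienol ether, while the equatorial C–Br and C–Cl bonds have no anti-periplanar ring hydrogen so E2 is slow at −78 °C; no stereocentre changes.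

Step 7
Reactants: 12 tert-butyl{[(6R,8S,9S)-8-bromo-9-chloro-1,1,9-trimethyl-5-[(trimethylsilyl)methyl]spiro[5.5]undeca-2,4-dien-3-yl]oxy}dimethylsilane
Product: 13 (2S,6S,8S,9S)-2,8-dibromo-9-chloro-1,1,9-trimethyl-5-[(trimethylsilyl)methyl]spiro[5.5]undec-4-en-3-one
Conditions: N-bromosuccinimide (1.05 equiv), chiral squaramide hydrogen-bond donor (10 mol%; tert-leucine 2-arylpyrrolidine amide carrying a 3,5-bis(trifluoromethyl)phenyl squaramide), toluene–hexane, −78 °C
Reagents that add atoms: N-bromosuccinimide, O=C1CCC(=O)N1Br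
Why: Proposed new method: squaramide-catalysed face-selective bromination of a ketone-derived silyl dienol ether, in which N-bromosuccinimide is insoluble in toluene–hexane at −78 °C and reacts only when bound to the chiral hydrogen-bond donor, which hands Br+ to the face of the C2=C3 enol ether that is syn to C7 while the bound succinimide anion takes the silyl group; ring A has no usable substrate bias toward the remote ring B centres, so the catalyst alone fixes (2S), and the closest known reaction type is the squaramide-catalysed enantioselective α-chlorination of silyl ketene acetals with N-chlorosuccinimide.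

Step 8
Reactants: 13 (2S,6S,8S,9S)-2,8-dibromo-9-chloro-1,1,9-trimethyl-5-[(trimethylsilyl)methyl]spiro[5.5]undec-4-en-3-one
Product: 14 (2S,6S,8S,9S)-2,8-dibromo-9-chloro-1,1,9-trimethyl-5-methylidenespiro[5.5]undecan-3-one
Conditions: Bu4NF (1.1 equiv), AcOH (1.5 equiv), THF, −40 °C, 20 min; cold pH 7 buffer; used directly
Reagents that add atoms: none
Why: Fluoride cleaves the allylic C–Si bond of this vinylogous α-silyl ketone and the resulting dienolate is protonated by acetic acid at the α-carbon C4 (kinetic deconjugative protonation), which leaves the C5=CH2 alkene out of conjugation; the buffered cold medium is not basic enough to enolise toward C2, so the C2–Br centre is kept.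

Step 9
Reactants: 14 (2S,6S,8S,9S)-2,8-dibromo-9-chloro-1,1,9-trimethyl-5-methylidenespiro[5.5]undecan-3-one
Product: 15 (2S,3R,6S,8S,9S)-2,8-dibromo-9-chloro-1,1,9-trimethyl-5-methylidenespiro[5.5]undecan-3-ol
Conditions: i-Bu2AlH (1.5 equiv), CH2Cl2, −78 °C; aq KNaC4H4O6 work-up
Reagents that add atoms: none
Why: Hydride reduction of the ketone in which the axial C1 methyl group, 1,3 to the carbonyl, blocks axial attack (as in 3,3,5-trimethylcyclohexanone), so the bulky aluminium hydride enters equatorially and gives the axial C3 alcohol cis to the equatorial C2 bromide, i.e. (3R); C–Br, C–Cl and the alkene are inert to i-Bu2AlH at −78 °C.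

## Compound list

1 | 5,5-dimethylcyclohexane-1,3-dione (dimedone) | CC1(C)CC(=O)CC(=O)C1 | starting material
2 | 2-methylpropan-1-ol | CC(C)CO | starting material
3 | 5,5-dimethyl-3-(2-methylpropoxy)cyclohex-2-en-1-one | CC(C)COC1=CC(=O)CC(C)(C)C1 | intermediate
4 | 6-[(dimethylamino)methyl]-5,5-dimethyl-3-(2-methylpropoxy)cyclohex-2-en-1-one (racemic Mannich base) | CC(C)COC1=CC(=O)C(CN(C)C)C(C)(C)C1 | intermediate
5 | {[6,6-dimethyl-4-(2-methylpropoxy)-2-oxocyclohex-3-en-1-yl]methyl}trimethylammonium iodide (racemic) | CC(C)COC1=CC(=O)C(C[N+](C)(C)C)C(C)(C)C1.[I-] | intermediate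
6 | 5,5-dimethyl-6-methylidene-3-(2-methylpropoxy)cyclohex-2-en-1-one | CC(C)COC1=CC(=O)C(=C)C(C)(C)C1 | intermediate
7 | isoprene (2-methylbuta-1,3-diene) | C=CC(C)=C | starting material
8 | (6R)-1,1,9-trimethyl-3-(2-methylpropoxy)spiro[5.5]undeca-3,8-dien-5-one | O=C1C=C(OCC(C)C)CC(C)(C)[C@]12CCC(C)=CC2 | intermediate
9 | (6R,8S,9S)-8-bromo-9-chloro-1,1,9-trimethyl-3-(2-methylpropoxy)spiro[5.5]undec-3-en-5-one | O=C1C=C(OCC(C)C)CC(C)(C)[C@]12CC[C@](C)(Cl)[C@@H](Br)C2 | intermediate
10 | (6R,8S,9S)-8-bromo-9-chloro-1,1,9-trimethyl-3-(2-methylpropoxy)-5-[(trimethylsilyl)methyl]spiro[5.5]undec-3-en-5-ol (C5 epimers) | C[Si](C)(C)CC1(O)C=C(OCC(C)C)CC(C)(C)[C@]12CC[C@](C)(Cl)[C@@H](Br)C2 | intermediate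
11 | (6R,8S,9S)-8-bromo-9-chloro-1,1,9-trimethyl-5-[(trimethylsilyl)methyl]spiro[5.5]undec-4-en-3-one | C[Si](C)(C)CC1=CC(=O)CC(C)(C)[C@]12CC[C@](C)(Cl)[C@@H](Br)C2 | intermediate
12 | tert-butyl{[(6R,8S,9S)-8-bromo-9-chloro-1,1,9-trimethyl-5-[(trimethylsilyl)methyl]spiro[5.5]undeca-2,4-dien-3-yl]oxy}dimethylsilane | C[Si](C)(C)CC1=CC(O[Si](C)(C)C(C)(C)C)=CC(C)(C)[C@]12CC[C@](C)(Cl)[C@@H](Br)C2 | intermediate
13 | (2S,6S,8S,9S)-2,8-dibromo-9-chloro-1,1,9-trimethyl-5-[(trimethylsilyl)methyl]spiro[5.5]undec-4-en-3-one | C[Si](C)(C)CC1=CC(=O)[C@@H](Br)C(C)(C)[C@]12CC[C@](C)(Cl)[C@@H](Br)C2 | intermediate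
14 | (2S,6S,8S,9S)-2,8-dibromo-9-chloro-1,1,9-trimethyl-5-methylidenespiro[5.5]undecan-3-one | C=C1CC(=O)[C@@H](Br)C(C)(C)[C@]12CC[C@](C)(Cl)[C@@H](Br)C2 | intermediate
15 | (2S,3R,6S,8S,9S)-2,8-dibromo-9-chloro-1,1,9-trimethyl-5-methylidenespiro[5.5]undecan-3-ol | C=C1C[C@@H](O)[C@@H](Br)C(C)(C)[C@]12CC[C@](C)(Cl)[C@@H](Br)C2 | target

## Step count and risk

Total step count: 9. Longest linear sequence: 9 steps (fully linear from dimedone).

The three steps most likely to fail:

Step 4, the new anchored bromochlorination. It may give the diaxial ring B isomer, the C8-chloro/C9-bromo regioisomer, or bromination of the enol ether. The fallback uses known chemistry, sets out from 8 and comes back at 11. Me3SiCH2Li/CeCl3 is added to 8 and the adduct is hydrolysed as in step 5; this passes through (6R)-1,1,9-trimethyl-3-(2-methylpropoxy)-5-[(trimethylsilyl)methyl]spiro[5.5]undeca-3,8-dien-5-ol F1 and gives (6R)-1,1,9-trimethyl-5-[(trimethylsilyl)methyl]spiro[5.5]undeca-4,8-dien-3-one F2. BrCl is then added without direction using Bu4N+ BrCl2− in CH2Cl2 at −78 °C, where only the electron-rich ring B alkene reacts. Compound 11 is separated by chromatography from its ring B diastereomer (6R,8R,9R)-8-bromo-9-chloro-1,1,9-trimethyl-5-[(trimethylsilyl)methyl]spiro[5.5]undec-4-en-3-one F3 (diequatorial against diaxial dihalide). F3 is returned to F2 with Zn in AcOH for another pass.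

Step 7, the new catalyst-controlled bromination. It may give poor facial selectivity, because an uncatalysed background reaction would deliver both C2 epimers. The fallback uses known reaction types, sets out from 12 and comes back at 13. Shi epoxidation of the silyl enol ether (fructose-derived ketone catalyst of the antipode that places oxygen on the face syn to C11, KHSO5, K2CO3, MeCN–dimethoxymethane–water, 0 °C) and dilute-acid work-up give (2R,6R,8S,9S)-8-bromo-9-chloro-2-hydroxy-1,1,9-trimethyl-5-[(trimethylsilyl)methyl]spiro[5.5]undec-4-en-3-one F4. Tf2O and 2,6-lutidine in CH2Cl2 at −78 °C give (2R,6R,8S,9S)-8-bromo-9-chloro-1,1,9-trimethyl-3-oxo-5-[(trimethylsilyl)methyl]spiro[5.5]undec-4-en-2-yl trifluoromethanesulfonate F5. LiBr in THF at 0 °C then displaces the α-keto triflate with inversion (the same kind of substitution that works on pantolactone triflate, also next to a quaternary carbon) to give 13.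

Step 8, the desilylative deconjugation. The dienolate could epimerise C2, undergo Favorskii-type closure onto C2–Br, or reprotonate to the conjugated methyl enone. The fallback sets out from 13 and comes back at 14, and avoids fluoride and any enolate. Catalytic Tf2NH (5 mol%) in wet CH2Cl2 at −40 °C protonates the enone oxygen, the β-silyl-stabilised hydroxyallyl cation loses its silyl group to water, and the dienol ketonises by protonation at C4. This fallback makes no new compound (F0).

## Further compounds

F1 | step 4 | (6R)-1,1,9-trimethyl-3-(2-methylpropoxy)-5-[(trimethylsilyl)methyl]spiro[5.5]undeca-3,8-dien-5-ol (C5 epimers) | C[Si](C)(C)CC1(O)C=C(OCC(C)C)CC(C)(C)[C@]12CCC(C)=CC2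
F2 | step 4 | (6R)-1,1,9-trimethyl-5-[(trimethylsilyl)methyl]spiro[5.5]undeca-4,8-dien-3-one | C[Si](C)(C)CC1=CC(=O)CC(C)(C)[C@]12CCC(C)=CC2
F3 | step 4 | (6R,8R,9R)-8-bromo-9-chloro-1,1,9-trimethyl-5-[(trimethylsilyl)methyl]spiro[5.5]undec-4-en-3-one | C[Si](C)(C)CC1=CC(=O)CC(C)(C)[C@]12CC[C@@](C)(Cl)[C@H](Br)C2
F4 | step 7 | (2R,6R,8S,9S)-8-bromo-9-chloro-2-hydroxy-1,1,9-trimethyl-5-[(trimethylsilyl)methyl]spiro[5.5]undec-4-en-3-one | C[Si](C)(C)CC1=CC(=O)[C@H](O)C(C)(C)[C@]12CC[C@](C)(Cl)[C@@H](Br)C2
F5 | step 7 | (2R,6R,8S,9S)-8-bromo-9-chloro-1,1,9-trimethyl-3-oxo-5-[(trimethylsilyl)methyl]spiro[5.5]undec-4-en-2-yl trifluoromethanesulfonate | C[Si](C)(C)CC1=CC(=O)[C@H](OS(=O)(=O)C(F)(F)F)C(C)(C)[C@]12CC[C@](C)(Cl)[C@@H](Br)C2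
F0 | step 8 | none | none
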